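The route rests on breaking the aryl ether bond O1–C8a of ring C. Because O1 links the benzylic stereocentre C2 to the ring A carbon C8a, the C2–O bond can be made early as a configurationally secure (S)-carbinol and left intact. A palladium-catalysed intramolecular C–O coupling of that hydroxyl with the C8a bromide then closes ring C in one operation with retention at C2. The precursor is an (S)-3-aryl-1-(2-bromoaryl)propane-1,3-diol derivative with free C2–OH, a triisopropylsilyl ether on the C4 oxygen (so that this oxygen cannot bind palladium and be oxidised), MOM-protected phenols and both prenyl groups.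

Key step: step 12

Remarks on the chemistry (assumptions):
- Flavanone numbering (O1, C2, C3, C4, C4a, C5 to C8, C8a; ring B primed) is used for open-chain compounds too. MOM = methoxymethyl, TIPS = triisopropylsilyl, prenyl = 3-methylbut-2-en-1-yl.
- C4 is carried as both configurations from step 9 to step 13, because step 14 converts it into the ketone; only C2 is controlled.
- A free C4 hydroxyl is not innocent in the coupling: after oxidative addition it can chelate the arylpalladium in a five-membered ring and transfer its carbinol hydrogen, giving debrominated ketone. The two hydroxyls are therefore differentiated by the order of events (aldol, silylation, then ketone reduction).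
- Commercial 3-hydroxy-4-methoxyacetophenone is used for ring B so that the methyl ketone needed for the aldol is present from the start.

Step 1
Reactants: 1 2-methylbut-3-en-2-ol
Product: 3 tert-butyl 2-methylbut-3-en-2-yl carbonate, via lithium 2-methylbut-3-en-2-olate 2 (not isolated)
Conditions: n-BuLi, THF, −78 → 0 °C; then Boc2O, 0 °C → rt; aq NH4Cl
Reagents that add atoms: di-tert-butyl dicarbonate, CC(C)(C)OC(=O)OC(=O)OC(C)(C)C
Why: Acylation of a preformed tertiary lithium alkoxide with Boc2O is a standard mixed-carbonate synthesis and avoids acid, which would ionise the tertiary allylic alcohol.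

Step 2
Reactants: 4 1-(3-hydroxy-4-methoxyphenyl)ethanone; 3 tert-butyl 2-methylbut-3-en-2-yl carbonate
Product: 5 1-[4-methoxy-3-(2-methylbut-3-en-2-yloxy)phenyl]ethanone
Conditions: 3 (1.5 equiv), Pd(PPh3)4 (2 mol%), 4 Å MS, THF, 0 °C → rt
Reagents that add atoms: none
Why: Tsuji–Trost O-allylation, in which decarboxylative ionisation of 3 gives a 1,1-dimethyl-π-allyl palladium cation and tert-butoxide, and the resulting phenoxide attacks the more substituted allyl terminus under kinetic control to give the tertiary ether.

Step 3
Reactants: 5 1-[4-methoxy-3-(2-methylbut-3-en-2-yloxy)phenyl]ethanone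
Product: 7 1-(3-hydroxy-4-methoxy-2-prenylphenyl)ethanone, via ring B cyclohexadienone 6 (not isolated)
Conditions: PhNEt2, 130 °C
Reagents that add atoms: none
Why: Aromatic Claisen rearrangement, whose [3,3] shift should deliver the allyl unit as a linear prenyl group to C2', the only unsubstituted ortho carbon (the other carries OMe), after which the dienone tautomerises to the phenol.

Step 4
Reactants: 7 1-(3-hydroxy-4-methoxy-2-prenylphenyl)ethanone
Product: 8 1-[4-methoxy-3-(methoxymethoxy)-2-prenylphenyl]ethanone
Conditions: MOMCl, i-Pr2NEt, CH2Cl2, 0 °C → rt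
Reagents that add atoms: chloromethyl methyl ether, COCCl
Why: Williamson-type MOM ether formation on a phenol with an amine base, which leaves the methyl ketone unenolised.

Step 5
Reactants: 9 5-bromoresorcinol
Product: 11 2-bromo-4,6-dihydroxybenzaldehyde, via aryl iminium chloride 10 (not isolated)
Conditions: POCl3, DMF, MeCN, 0 °C → rt; then H2O, 50 °C
Reagents that add atoms: N,N-dimethylformamide, CN(C)C=O; water, O
Why: Vilsmeier–Haack formylation, in which the chloroiminium ion attacks para to one hydroxyl and ortho to the other (the usual site in 5-substituted resorcinols such as orcinol and olivetol), placing the formyl group next to bromine after hydrolysis of the iminium salt.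

Step 6
Reactants: 11 2-bromo-4,6-dihydroxybenzaldehyde; 3 tert-butyl 2-methylbut-3-en-2-yl carbonate
Product: 12 2-bromo-6-hydroxy-4-(2-methylbut-3-en-2-yloxy)benzaldehyde
Conditions: 3 (1.2 equiv), Pd(PPh3)4 (2 mol%), 4 Å MS, THF, 0 °C
Reagents that add atoms: none
Why: Tsuji–Trost O-allylation as in step 2, selective for the hydroxyl para to the formyl group because the ortho hydroxyl is held in a hydrogen bond to the aldehyde, while oxidative addition to the aryl bromide is far slower than ionisation of the allylic carbonate at 0 °C.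

Step 7
Reactants: 12 2-bromo-6-hydroxy-4-(2-methylbut-3-en-2-yloxy)benzaldehyde
Product: 14 6-bromo-2,4-dihydroxy-3-prenylbenzaldehyde, via ring A cyclohexadienone 13 (not isolated)
Conditions: PhNEt2, 120 °C
Reagents that add atoms: none
Why: Aromatic Claisen rearrangement to the carbon between the two oxygens, the site favoured in 4-allyloxy-2-hydroxyaryl carbonyl compounds by the bond fixation of the chelated ring (the other ortho carbon is also crowded by bromine), followed by tautomerisation of the dienone.

Step 8
Reactants: 14 6-bromo-2,4-dihydroxy-3-prenylbenzaldehyde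
Product: 15 6-bromo-2,4-bis(methoxymethoxy)-3-prenylbenzaldehyde
Conditions: MOMCl (3 equiv), i-Pr2NEt (4 equiv), CH2Cl2, 0 → 40 °C
Reagents that add atoms: chloromethyl methyl ether, COCCl
Why: Double MOM ether formation, run with excess reagent and gentle warming because one hydroxyl is hydrogen-bonded to the aldehyde and flanked by the prenyl group.

Step 9
Reactants: 8 1-[4-methoxy-3-(methoxymethoxy)-2-prenylphenyl]ethanone; 15 6-bromo-2,4-bis(methoxymethoxy)-3-prenylbenzaldehyde
Product: 17 racemic 3-[6-bromo-2,4-bis(methoxymethoxy)-3-prenylphenyl]-3-hydroxy-1-[4-methoxy-3-(methoxymethoxy)-2-prenylphenyl]propan-1-one, via lithium enolate 16 (not isolated)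
Conditions: LDA, THF, −78 °C; then 15, −78 °C; AcOH quench at −78 °C
Reagents that add atoms: none
Why: Directed aldol addition of a preformed lithium enolate (the methyl group is the only enolisable site) to a non-enolisable aldehyde forms C3–C4, with a cold acidic quench to prevent retro-aldol and dehydration; the C4 carbinol is deliberately left racemic because step 14 oxidises it.

Step 10
Reactants: 17 racemic aldol
Product: 18 racemic 3-[6-bromo-2,4-bis(methoxymethoxy)-3-prenylphenyl]-1-[4-methoxy-3-(methoxymethoxy)-2-prenylphenyl]-3-[(triisopropylsilyl)oxy]propan-1-one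
Conditions: TIPSOTf (1.2 equiv), 2,6-lutidine, CH2Cl2, −40 → 0 °C
Reagents that add atoms: triisopropylsilyl trifluoromethanesulfonate, CC(C)[Si](OS(=O)(=O)C(F)(F)F)(C(C)C)C(C)C
Why: Silylation of a hindered secondary alcohol with a silyl triflate and a hindered pyridine base, using TIPS because it resists 1,5-migration to a neighbouring hydroxyl under carbonate base and survives the next two steps.

Step 11
Reactants: 18 racemic TIPS-protected β-silyloxy ketone
Product: 19 (1S)-3-[6-bromo-2,4-bis(methoxymethoxy)-3-prenylphenyl]-1-[4-methoxy-3-(methoxymethoxy)-2-prenylphenyl]-3-[(triisopropylsilyl)oxy]propan-1-ol (both C3 epimers, i.e. both configurations at flavanone C4)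
Conditions: (R)-Me-CBS oxazaborolidine [(R)-1-methyl-3,3-diphenyltetrahydro-1H,3H-pyrrolo[1,2-c][1,3,2]oxazaborole] (20 mol%), catecholborane, toluene, −78 → −40 °C; aqueous work-up
Reagents that add atoms: none
Why: Corey–Bakshi–Shibata reduction, in which the (R)-oxazaborolidine binds the carbonyl oxygen anti to the aryl group and delivers hydride to the Re face, so C2 should be set as (S) under catalyst control for both C4 epimers, while catecholborane does not hydroborate the trisubstituted prenyl alkenes at this temperature.

Step 12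
Reactants: 19 (1S)-bromo carbinol with C4–OTIPS
Product: 20 (2S)-2-[4-methoxy-3-(methoxymethoxy)-2-prenylphenyl]-5,7-bis(methoxymethoxy)-6-prenyl-4-[(triisopropylsilyl)oxy]chromane (both C4 epimers)
Conditions: Pd(OAc)2 (5 mol%), 2-(di-tert-butylphosphino)-1,1'-binaphthyl (6 mol%, racemic ligand suffices), Cs2CO3 (1.5 equiv), toluene, 80 °C
Reagents that add atoms: none
Why: Oxidative addition of the C8a–Br bond to zerovalent palladium (generated in situ from Pd(OAc)2 and the phosphine) is followed by coordination and carbonate-assisted deprotonation of the C2 hydroxyl to give a seven-membered arylpalladium alkoxide, and C–O reductive elimination from it forms O1–C8a. The closest known reaction is the Buchwald–Hartwig-type intramolecular etherification of aryl bromides with secondary alcohols, which gives 2-substituted chromans without loss of enantiopurity. Ring C is closed as a six-membered ring by formal 6-exo attack of the tethered oxygen on the arene carbon through that palladacycle. No stereocentre is formed: C2 stays (S) because none of its bonds is broken, and both C4 epimers should cyclise. The step needs the C2 oxygen to be the only one that reaches palladium, which the TIPS ether on C4 secures, and it needs reductive elimination to outrun β-hydride loss from the C2 alkoxide, which the bulky electron-rich di-tert-butylphosphine is meant to ensure. Because C4 is a silyl ether and not a ketone, C3 carries no acidic hydrogens, so the carbonate base cannot trigger retro-aldol cleavage or elimination to a chalcone.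

Step 13
Reactants: 20 (2S)-4-silyloxyflavan
Product: 21 (2S)-2-[4-methoxy-3-(methoxymethoxy)-2-prenylphenyl]-5,7-bis(methoxymethoxy)-6-prenylchroman-4-ol (both C4 epimers)
Conditions: TBAF, THF, 0 °C → rt; aq NH4Cl
Reagents that add atoms: none
Why: Fluoride-induced silyl ether cleavage, harmless here because the flavan has no base-labile stereocentre at this stage.

Step 14
Reactants: 21 (2S)-flavan-4-ol
Product: 22 (2S)-2-[4-methoxy-3-(methoxymethoxy)-2-prenylphenyl]-5,7-bis(methoxymethoxy)-6-prenylchroman-4-one
Conditions: Dess–Martin periodinane, NaHCO3, CH2Cl2, 0 °C → rt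
Reagents that add atoms: none
Why: Dess–Martin oxidation of a secondary benzylic alcohol under bicarbonate buffering should converge both C4 epimers on one ketone without opening ring C, so C2 is not epimerised.

Step 15
Reactants: 22 (2S)-tris-MOM flavanone
Product: 23 (2S)-5,7-dihydroxy-2-(3-hydroxy-4-methoxy-2-prenylphenyl)-6-prenylchroman-4-one (CNP0306216.1)
Conditions: HCl (1.25 M in MeOH), 0 °C → rt, quenched with NaHCO3 as soon as conversion is complete
Reagents that add atoms: none
Why: Acid-catalysed transacetalisation of the three aryl MOM ethers in methanol, with dilute acid, low temperature and early quenching chosen to avoid addition of the freed phenols to the ortho prenyl groups and acid-mediated opening of ring C.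

Compound list
1 | 2-methylbut-3-en-2-ol | CC(C)(O)C=C | starting material
2 | lithium 2-methylbut-3-en-2-olate (formed in the flask, not isolated) | [Li+].[O-]C(C)(C)C=C | intermediate
3 | tert-butyl 2-methylbut-3-en-2-yl carbonate | CC(C)(C)OC(=O)OC(C)(C)C=C | intermediate
4 | 1-(3-hydroxy-4-methoxyphenyl)ethanone | CC(=O)c1ccc(OC)c(O)c1 | starting material
5 | 1-[4-methoxy-3-(2-methylbut-3-en-2-yloxy)phenyl]ethanone | CC(=O)c1ccc(OC)c(OC(C)(C)C=C)c1 | intermediate
6 | 2-acetyl-5-methoxy-1-prenylcyclohexa-2,4-dien-6-one, ring B Claisen dienone (racemic, not isolated) | CC(=O)C1=CC=C(OC)C(=O)C1CC=C(C)C | intermediate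
7 | 1-(3-hydroxy-4-methoxy-2-prenylphenyl)ethanone | CC(=O)c1ccc(OC)c(O)c1CC=C(C)C | intermediate
8 | 1-[4-methoxy-3-(methoxymethoxy)-2-prenylphenyl]ethanone | CC(=O)c1ccc(OC)c(OCOC)c1CC=C(C)C | intermediate
9 | 5-bromoresorcinol | Oc1cc(O)cc(Br)c1 | starting material
10 | (2-bromo-4,6-dihydroxybenzylidene)dimethyliminium chloride (not isolated) | C[N+](C)=Cc1c(O)cc(O)cc1Br.[Cl-] | intermediate
11 | 2-bromo-4,6-dihydroxybenzaldehyde | O=Cc1c(O)cc(O)cc1Br | intermediate
12 | 2-bromo-6-hydroxy-4-(2-methylbut-3-en-2-yloxy)benzaldehyde | O=Cc1c(O)cc(OC(C)(C)C=C)cc1Br | intermediate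
13 | 6-bromo-2-hydroxy-4-oxo-3-prenylcyclohexa-1,5-diene-1-carbaldehyde, ring A Claisen dienone (racemic, not isolated) | O=CC1=C(O)C(CC=C(C)C)C(=O)C=C1Br | intermediate
14 | 6-bromo-2,4-dihydroxy-3-prenylbenzaldehyde | O=Cc1c(Br)cc(O)c(CC=C(C)C)c1O | intermediate
15 | 6-bromo-2,4-bis(methoxymethoxy)-3-prenylbenzaldehyde | O=Cc1c(Br)cc(OCOC)c(CC=C(C)C)c1OCOC | intermediate
16 | lithium enolate of 8 (not isolated) | [Li+].[O-]C(=C)c1ccc(OC)c(OCOC)c1CC=C(C)C | intermediate
17 | racemic 3-[6-bromo-2,4-bis(methoxymethoxy)-3-prenylphenyl]-3-hydroxy-1-[4-methoxy-3-(methoxymethoxy)-2-prenylphenyl]propan-1-one | COc1ccc(C(=O)CC(O)c2c(Br)cc(OCOC)c(CC=C(C)C)c2OCOC)c(CC=C(C)C)c1OCOC | intermediate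
18 | racemic 3-[6-bromo-2,4-bis(methoxymethoxy)-3-prenylphenyl]-1-[4-methoxy-3-(methoxymethoxy)-2-prenylphenyl]-3-[(triisopropylsilyl)oxy]propan-1-one | COc1ccc(C(=O)CC(O[Si](C(C)C)(C(C)C)C(C)C)c2c(Br)cc(OCOC)c(CC=C(C)C)c2OCOC)c(CC=C(C)C)c1OCOC | intermediate
19 | (1S)-3-[6-bromo-2,4-bis(methoxymethoxy)-3-prenylphenyl]-1-[4-methoxy-3-(methoxymethoxy)-2-prenylphenyl]-3-[(triisopropylsilyl)oxy]propan-1-ol, both C3 epimers | COc1ccc([C@@H](O)CC(O[Si](C(C)C)(C(C)C)C(C)C)c2c(Br)cc(OCOC)c(CC=C(C)C)c2OCOC)c(CC=C(C)C)c1OCOC | intermediate
20 | (2S)-2-[4-methoxy-3-(methoxymethoxy)-2-prenylphenyl]-5,7-bis(methoxymethoxy)-6-prenyl-4-[(triisopropylsilyl)oxy]chromane, both C4 epimers | COc1ccc([C@@H]2CC(O[Si](C(C)C)(C(C)C)C(C)C)c3c(cc(OCOC)c(CC=C(C)C)c3OCOC)O2)c(CC=C(C)C)c1OCOC | intermediate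
21 | (2S)-2-[4-methoxy-3-(methoxymethoxy)-2-prenylphenyl]-5,7-bis(methoxymethoxy)-6-prenylchroman-4-ol, both C4 epimers | COc1ccc([C@@H]2CC(O)c3c(cc(OCOC)c(CC=C(C)C)c3OCOC)O2)c(CC=C(C)C)c1OCOC | intermediate
22 | (2S)-2-[4-methoxy-3-(methoxymethoxy)-2-prenylphenyl]-5,7-bis(methoxymethoxy)-6-prenylchroman-4-one | COc1ccc([C@@H]2CC(=O)c3c(cc(OCOC)c(CC=C(C)C)c3OCOC)O2)c(CC=C(C)C)c1OCOC | intermediate
23 | (2S)-5,7-dihydroxy-2-(3-hydroxy-4-methoxy-2-prenylphenyl)-6-prenylchroman-4-one (CNP0306216.1) | COc1ccc([C@@H]2CC(=O)c3c(cc(O)c(CC=C(C)C)c3O)O2)c(CC=C(C)C)c1O | target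

Total step count: 15.
Longest linear sequence: 11 steps (steps 5 to 15 from 5-bromoresorcinol; the branch through steps 1 to 4 and 9 to 15 is equally long).

Steps most likely to fail

1. Step 12 (ring C closure). Oxidative addition into the electron-rich, ortho-branched aryl bromide may be slow, and the arylpalladium alkoxide may lose a β-hydride from C2 faster than it forms the C–O bond, which would consume the substrate by debromination and carbinol oxidation. The fallback installs the oxygen on C8a first and closes ring C at O1–C2 by a Mitsunobu displacement with inversion. It sets out from 18. Miyaura borylation (PdCl2(dppf), bis(pinacolato)diboron, KOAc, dioxane, 80 °C) should give the aryl pinacol boronate F1, and NaBO3·4H2O in THF–water should oxidise it to the C8a phenol F2. Reduction with the (S)-oxazaborolidine and catecholborane should then give the (1R)-carbinol phenol F3, and PPh3/DIAD in THF at 0 °C should close the ring with inversion to give 20, where the route is rejoined. The para-methoxy group of ring B makes this benzylic displacement prone to partial ionisation, which is why it is held in reserve only.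

2. Step 11 (setting C2). Facial discrimination may be insufficient because both flanks of the ketone are bulky and the ortho prenyl group twists the aryl ring, or induction may be mismatched for one C4 epimer; either would lower the enantiomeric purity at C2. The fallback moves the enantioselective step to the unprotected 1,3-dicarbonyl stage with a different catalyst class. It sets out from 17. Dess–Martin oxidation should give the 1,3-diketone F4, and transfer hydrogenation with RuCl(p-cymene)[(S,S)-TsDPEN] in HCO2H–Et3N, the established way from 1,3-diaryl-1,3-diketones to anti-1,3-diols, should give the anti-(1S,3S)-diol F5. Because F5 has a free C4 hydroxyl, it would be cyclised with copper instead of palladium (CuI, 3,4,7,8-tetramethyl-1,10-phenanthroline, Cs2CO3, toluene, 110 °C; Ullmann-type etherification, where alkoxide β-hydride loss is much less facile). This should give the (2S,4S) epimer of 21, where the route is rejoined.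

3. Step 15 (MOM removal). A liberated phenol may add to its ortho prenyl alkene under acid (chroman formation), and prolonged acid exposure may cause slow racemisation at C2 through opening of ring C. The fallback cleaves the aryl MOM ethers without protic acid. It sets out from 22: TMSOTf and 2,2'-bipyridyl in CH2Cl2 at 0 °C should convert the three aryl MOM ethers into trimethylsilyl ethers, giving the tris(trimethylsilyl) ether F6, and addition of water at 0 °C should hydrolyse it to 23.

Further compounds
F1 | step 12 | racemic 3-[2,4-bis(methoxymethoxy)-3-prenyl-6-(4,4,5,5-tetramethyl-1,3,2-dioxaborolan-2-yl)phenyl]-1-[4-methoxy-3-(methoxymethoxy)-2-prenylphenyl]-3-[(triisopropylsilyl)oxy]propan-1-one | COc1ccc(C(=O)CC(O[Si](C(C)C)(C(C)C)C(C)C)c2c(B3OC(C)(C)C(C)(C)O3)cc(OCOC)c(CC=C(C)C)c2OCOC)c(CC=C(C)C)c1OCOC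
F2 | step 12 | racemic 3-[6-hydroxy-2,4-bis(methoxymethoxy)-3-prenylphenyl]-1-[4-methoxy-3-(methoxymethoxy)-2-prenylphenyl]-3-[(triisopropylsilyl)oxy]propan-1-one | COc1ccc(C(=O)CC(O[Si](C(C)C)(C(C)C)C(C)C)c2c(O)cc(OCOC)c(CC=C(C)C)c2OCOC)c(CC=C(C)C)c1OCOC
F3 | step 12 | (1R)-3-[6-hydroxy-2,4-bis(methoxymethoxy)-3-prenylphenyl]-1-[4-methoxy-3-(methoxymethoxy)-2-prenylphenyl]-3-[(triisopropylsilyl)oxy]propan-1-ol, both C3 epimers | COc1ccc([C@H](O)CC(O[Si](C(C)C)(C(C)C)C(C)C)c2c(O)cc(OCOC)c(CC=C(C)C)c2OCOC)c(CC=C(C)C)c1OCOC
F4 | step 11 | 1-[6-bromo-2,4-bis(methoxymethoxy)-3-prenylphenyl]-3-[4-methoxy-3-(methoxymethoxy)-2-prenylphenyl]propane-1,3-dione | COc1ccc(C(=O)CC(=O)c2c(Br)cc(OCOC)c(CC=C(C)C)c2OCOC)c(CC=C(C)C)c1OCOC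
F5 | step 11 | anti-(1S,3S)-1-[6-bromo-2,4-bis(methoxymethoxy)-3-prenylphenyl]-3-[4-methoxy-3-(methoxymethoxy)-2-prenylphenyl]propane-1,3-diol | COc1ccc([C@@H](O)C[C@H](O)c2c(Br)cc(OCOC)c(CC=C(C)C)c2OCOC)c(CC=C(C)C)c1OCOC
F6 | step 15 | (2S)-2-[4-methoxy-2-prenyl-3-(trimethylsilyloxy)phenyl]-6-prenyl-5,7-bis(trimethylsilyloxy)chroman-4-one | COc1ccc([C@@H]2CC(=O)c3c(cc(O[Si](C)(C)C)c(CC=C(C)C)c3O[Si](C)(C)C)O2)c(CC=C(C)C)c1O[Si](C)(C)C
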